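**Plan**

1. Retrosynthesis: the O11 acetate and the C11–C12 bond are cut first (vinylogous Mukaiyama aldol on an albicanal-type aldehyde). The C8 methylidene/C9–H pair is traced back to an allylsilane on a C8=C9 double bond. Ring B is then a cyclohexene whose C5–C10 and C6–C7 bonds are cut together by a retro-[4+2]. The acyclic triene is cut at C1–C10 (B-alkyl Suzuki–Miyaura) and at C8–C9 (carbomagnesiation of but-2-yn-1-ol).
2. Forward: two small fragments are joined to an acyclic triene; rings A and B close together in one intramolecular Diels–Alder reaction; the C6 acyl helper is removed (hydrolysis, Barton decarboxylation); protodesilylation unveils the exocyclic alkene; the C11–C15 chain is added last.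
3. Enabling feature: the exocyclic C8=CH2 next to C9–H is the SE2' retron of a ring B cyclohexene (C8=C9) carrying CH2SiMe3 on C8. Ring B (C5–C10) is therefore the adduct of a C7=C8–C9=C10 diene and a C5=C6 dienophile, and ring A (C1–C5, C10) is simply the four-carbon tether C1–C4 between diene terminus C10 and dienophile carbon C5.
4. Stereochemistry: the only bought stereocentre is C4 of (4S)-4-benzyl-1,3-oxazolidin-2-one on the dienophile. It sets C5 and C10 in the cycloaddition (face control and endo, trans-fused closure); C10 then directs the protonation that sets C9; C9 directs the Felkin–Anh aldol that sets C11; the 13E alkene comes from the aldol.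

Key step: step 6

Remark: positions are named by drimane/labdane numbering (decalin C1–C10, gem-dimethyl on C4, angular methyl on C10, ring A = C1–C5 + C10, ring B = C5–C10, side chain C11–C15); TBS = tert-butyldimethylsilyl; compounds 1, 2, 5, 8, 9 and 23 are taken to be commercial.

**Route**

Step 1
Reactants: 1 2,2-dimethylpent-4-enal; 2 malonic acid
Product: 4 (2E)-4,4-dimethylhepta-2,6-dienoic acid, via alkylidenemalonic acid 3 (not isolated)
Conditions: pyridine, piperidine (cat.), 100 °C
Reagents that add atoms: none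
Why: Doebner–Knoevenagel condensation; the non-enolisable aldehyde condenses with malonic acid and the diacid loses CO2 in hot pyridine to give the E acid, which cannot deconjugate because C4 is quaternary.

Step 2
Reactants: 4 (2E)-4,4-dimethylhepta-2,6-dienoic acid; 5 (4S)-4-benzyl-1,3-oxazolidin-2-one
Product: 7 (4S)-4-benzyl-3-[(2E)-4,4-dimethylhepta-2,6-dienoyl]-1,3-oxazolidin-2-one, via mixed pivalic anhydride 6 (not isolated)
Conditions: PivCl, Et3N, THF, −20 °C; then 5, LiCl, rt
Reagents that add atoms: none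
Why: N-acylation of the oxazolidinone through the mixed anhydride (LiCl/Et3N protocol) needs no strong base, keeps the E enoyl unit, and the hindered pivaloyl carbonyl is not attacked.

Step 3
Reactants: 8 (2-bromoprop-2-en-1-yl)trimethylsilane; 9 but-2-yn-1-ol
Product: 12 (2Z)-3-iodo-2-[3-(trimethylsilyl)prop-1-en-2-yl]but-2-en-1-ol, via alkenyl Grignard reagent 10 (not isolated), via cyclic magnesium alkoxide 11 (not isolated)
Conditions: Mg, THF, rt (10, 2.5 equiv); then 9, THF/toluene, 70 °C; then I2, THF, −20 °C; aq NH4Cl/Na2S2O3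
Reagents that add atoms: iodine (II)
Why: magnesium-mediated anti-carbomagnesiation of a propargylic alkoxide: one equivalent of 10 deprotonates 9, the next delivers its alkenyl group to the alkyne carbon beside the carbinol while magnesium ends anti on the far carbon, held by the alkoxide in the five-membered chelate 11, and iodinolysis with retention should give the 2Z iodide (CH2OH cis to I, methyl cis to the silylmethylvinyl group).

Step 4
Reactants: 12 (2Z)-3-iodo-2-[3-(trimethylsilyl)prop-1-en-2-yl]but-2-en-1-ol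
Product: 13 tert-butyl({(2Z)-3-iodo-2-[3-(trimethylsilyl)prop-1-en-2-yl]but-2-en-1-yl}oxy)dimethylsilane
Conditions: TBSCl, imidazole, DMF, rt
Reagents that add atoms: tert-butyldimethylsilyl chloride (CC(C)(C)[Si](C)(C)Cl)
Why: standard imidazole-assisted silylation of the primary allylic alcohol; no stereocentre is involved and the alkene geometry is untouched.

Step 5
Reactants: 7 (4S)-4-benzyl-3-[(2E)-4,4-dimethylhepta-2,6-dienoyl]-1,3-oxazolidin-2-one; 13 tert-butyl({(2Z)-3-iodo-2-[3-(trimethylsilyl)prop-1-en-2-yl]but-2-en-1-yl}oxy)dimethylsilane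
Product: 15 (4S)-4-benzyl-3-[(2E,8Z)-9-({[tert-butyl(dimethyl)silyl]oxy}methyl)-4,4,8-trimethyl-10-[(trimethylsilyl)methyl]undeca-2,8,10-trienoyl]-1,3-oxazolidin-2-one, via B-alkyl-9-borabicyclononane 14 (not isolated)
Conditions: 9-BBN-H, THF, 0 °C → rt; then 13, PdCl2(dppf) (5 mol %; dppf = 1,1'-bis(diphenylphosphino)ferrocene), AsPh3, aq K3PO4, DMF, rt
Reagents that add atoms: none
Why: 9-BBN-H hydroborates only the monosubstituted alkene of 7 (the hindered, electron-poor enoyl alkene is left), and the B-alkyl Suzuki–Miyaura coupling with the alkenyl iodide proceeds with retention, fixing the 8Z geometry (tether cis to CH2OTBS and trans to the C8 vinyl unit, as the cycloaddition requires).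

Step 6
Reactants: 15 (4S)-4-benzyl-3-[(2E,8Z)-9-({[tert-butyl(dimethyl)silyl]oxy}methyl)-4,4,8-trimethyl-10-[(trimethylsilyl)methyl]undeca-2,8,10-trienoyl]-1,3-oxazolidin-2-one
Product: 16 (4S)-4-benzyl-3-{[(1S,4aS,8aS)-4-({[tert-butyl(dimethyl)silyl]oxy}methyl)-4a,8,8-trimethyl-3-[(trimethylsilyl)methyl]-1,2,4a,5,6,7,8,8a-octahydronaphthalen-1-yl]carbonyl}-1,3-oxazolidin-2-one (trans-fused cycloadduct)
Conditions: Me2AlCl (1.5 equiv), CH2Cl2, −30 °C → 0 °C; aq potassium sodium tartrate
Reagents that add atoms: none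
Why: Excess Me2AlCl turns the imide into a cationic bidentate dimethylaluminium chelate with an s-cis enoyl unit, and this very electron-poor dienophile (C5=C6) undergoes a concerted, asynchronous [4+2] cycloaddition with the tethered, electron-rich tetrasubstituted diene (C7=C8–C9=C10). The closest known reaction type is the Lewis acid-promoted intramolecular Diels–Alder reaction of (2E,8E,10E)-trienoyl oxazolidinones, which gives trans-fused octalins under auxiliary control. Ring B closes as the cyclohexene of the [4+2] itself (C6–C7 and C5–C10 bonds), and ring A closes in the same event as the six-membered ring spanned by the tether C1–C4 when the C5–C10 bond forms (type 1 intramolecular mode, 1,7,9-decatriene to bicyclo[4.4.0]decene). C5 is set by the auxiliary, whose benzyl group covers one face of the chelated s-cis enoyl unit so that the diene adds to the C6-si face (5S); C10 is set relative to C5 by the endo transition state (chelated carbonyl under the diene, E dienophile, tether on the outside of the diene terminus), which gives the trans ring fusion with the C10 methyl anti to H-5, and the temporary C6 centre follows from the E dienophile. The step needs facial selectivity (auxiliary), endo over exo closure (favoured by the cationic complex, which must outweigh the developing 1,3-diaxial contact of the C4 and C10 methyl groups) and cycloaddition in preference to allylsilane side reactions (the tether allows only the C5–C10/C6–C7 bonding mode and Me2AlCl scavenges protons). The inside methyl on the diene terminus slows the reaction, but the four donor substituents of the diene and the cationic dienophile should compensate.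

Step 7
Reactants: 16 (4S)-4-benzyl-3-{[(1S,4aS,8aS)-4-({[tert-butyl(dimethyl)silyl]oxy}methyl)-4a,8,8-trimethyl-3-[(trimethylsilyl)methyl]-1,2,4a,5,6,7,8,8a-octahydronaphthalen-1-yl]carbonyl}-1,3-oxazolidin-2-one
Product: 18 (1S,4aS,8aS)-4-({[tert-butyl(dimethyl)silyl]oxy}methyl)-4a,8,8-trimethyl-3-[(trimethylsilyl)methyl]-1,2,4a,5,6,7,8,8a-octahydronaphthalene-1-carboxylic acid, via lithium percarboxylate 17 (not isolated)
Conditions: LiOH, H2O2, THF/H2O, 0 °C; aq Na2SO3; 1 M HCl to pH 4 (0 °C)
Reagents that add atoms: hydrogen peroxide (OO)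
Why: hydroperoxide cleavage of the N-acyloxazolidinone; the small, highly nucleophilic hydroperoxide anion attacks the exocyclic carbonyl even of this hindered acyl group, sulfite reduces the peracid, the auxiliary is recovered, and C5/C10 are not affected.

Step 8
Reactants: 18 (1S,4aS,8aS)-4-({[tert-butyl(dimethyl)silyl]oxy}methyl)-4a,8,8-trimethyl-3-[(trimethylsilyl)methyl]-1,2,4a,5,6,7,8,8a-octahydronaphthalene-1-carboxylic acid
Product: 20 tert-butyl(dimethyl)({(4aS,8aS)-5,5,8a-trimethyl-2-[(trimethylsilyl)methyl]-3,4,4a,5,6,7,8,8a-octahydronaphthalen-1-yl}methoxy)silane, via thiohydroxamate ester 19 (not isolated)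
Conditions: N-hydroxypyridine-2-thione, DCC, DMAP (cat.), CH2Cl2, rt, dark; then t-BuSH, hν (tungsten lamp), rt
Reagents that add atoms: none
Why: Barton reductive decarboxylation; the thiohydroxamate ester fragments under visible light to the secondary C6 radical, which takes hydrogen from t-BuSH, and the neutral radical chain leaves the allylsilane, the silyl ether and C5/C10 untouched.

Step 9
Reactants: 20 tert-butyl(dimethyl)({(4aS,8aS)-5,5,8a-trimethyl-2-[(trimethylsilyl)methyl]-3,4,4a,5,6,7,8,8a-octahydronaphthalen-1-yl}methoxy)silane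
Product: 21 [(1S,4aS,8aS)-5,5,8a-trimethyl-2-methylidenedecahydronaphthalen-1-yl]methanol (albicanol skeleton)
Conditions: TsOH·H2O (0.3 equiv), MeOH/CH2Cl2 (1:2), 0 °C → rt; NaHCO3
Reagents that add atoms: none
Why: acid-mediated SE2' protodesilylation of the allylsilane; the proton should add to C9 axially from the α face, anti to the axial C10 methyl, giving the β-silyl tertiary cation at C8 that loses silicon to methanol to form the exocyclic alkene with H-9 trans to the angular methyl (C11 equatorial), and the same acid removes the primary TBS ether by methanolysis.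

Step 10
Reactants: 21 [(1S,4aS,8aS)-5,5,8a-trimethyl-2-methylidenedecahydronaphthalen-1-yl]methanol
Product: 22 (1S,4aS,8aS)-5,5,8a-trimethyl-2-methylidenedecahydronaphthalene-1-carbaldehyde
Conditions: Dess–Martin periodinane, NaHCO3, CH2Cl2, 0 °C → rt
Reagents that add atoms: none
Why: buffered Dess–Martin oxidation gives the β,γ-unsaturated aldehyde under neutral conditions that should avoid epimerisation at C9 and migration of the exocyclic alkene into conjugation.

Step 11
Reactants: 23 methyl 3-methylbut-2-enoate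
Product: 25 tert-butyl[(1-methoxy-3-methylbuta-1,3-dien-1-yl)oxy]dimethylsilane, via lithium dienolate 24 (not isolated)
Conditions: LiN(i-Pr)2, THF, −78 °C; then TBSCl, DMPU, −78 °C → rt
Reagents that add atoms: tert-butyldimethylsilyl chloride (CC(C)(C)[Si](C)(C)Cl)
Why: γ-deprotonation of the β,β-dimethylacrylate gives the cross-conjugated lithium dienolate, which is O-silylated to the silyl ketene acetal used as the vinylogous nucleophile (its ketene acetal geometry is immaterial).

Step 12
Reactants: 22 (1S,4aS,8aS)-5,5,8a-trimethyl-2-methylidenedecahydronaphthalene-1-carbaldehyde; 25 tert-butyl[(1-methoxy-3-methylbuta-1,3-dien-1-yl)oxy]dimethylsilane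
Product: 26 methyl (2E,5S)-5-hydroxy-3-methyl-5-[(1S,4aS,8aS)-5,5,8a-trimethyl-2-methylidenedecahydronaphthalen-1-yl]pent-2-enoate
Conditions: B(C6F5)3 (0.2 equiv), i-PrOH (1.1 equiv), Et2O, −78 °C → −50 °C
Reagents that add atoms: none
Why: vinylogous Mukaiyama aldol reaction; the bulky Lewis acid activates the aldehyde, the silyl dienolate attacks through its γ-carbon in an open transition state that gives the E enoate, and Felkin–Anh control by C9 (quaternary C10 anti to the nucleophile, H-9 on the side of approach) should give the 11S alcohol, with i-PrOH taking over the silyl group.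

Step 13
Reactants: 26 methyl (2E,5S)-5-hydroxy-3-methyl-5-[(1S,4aS,8aS)-5,5,8a-trimethyl-2-methylidenedecahydronaphthalen-1-yl]pent-2-enoate
Product: 27 methyl (2E,5S)-5-acetoxy-3-methyl-5-[(1S,4aS,8aS)-5,5,8a-trimethyl-2-methylidenedecahydronaphthalen-1-yl]pent-2-enoate (target)
Conditions: Ac2O, DMAP (cat.), pyridine, CH2Cl2, rt
Reagents that add atoms: acetic anhydride (CC(=O)OC(C)=O)
Why: DMAP-catalysed acetylation of the hindered secondary alcohol under mildly basic conditions that should neither eliminate toward the dienoate nor touch any stereocentre.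

**Compound list**

1 | 2,2-dimethylpent-4-enal | C=CCC(C)(C)C=O | starting material
2 | malonic acid | OC(=O)CC(=O)O | starting material
3 | (2,2-dimethylpent-4-en-1-ylidene)propanedioic acid | C=CCC(C)(C)C=C(C(=O)O)C(=O)O | intermediate (not isolated)
4 | (2E)-4,4-dimethylhepta-2,6-dienoic acid | C=CCC(C)(C)/C=C/C(=O)O | intermediate
5 | (4S)-4-benzyl-1,3-oxazolidin-2-one | O=C1N[C@@H](Cc2ccccc2)CO1 | starting material
6 | (2E)-4,4-dimethylhepta-2,6-dienoic pivalic anhydride | C=CCC(C)(C)/C=C/C(=O)OC(=O)C(C)(C)C | intermediate (not isolated)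
7 | (4S)-4-benzyl-3-[(2E)-4,4-dimethylhepta-2,6-dienoyl]-1,3-oxazolidin-2-one | C=CCC(C)(C)/C=C/C(=O)N1[C@@H](Cc2ccccc2)COC1=O | intermediate
8 | (2-bromoprop-2-en-1-yl)trimethylsilane | C=C(Br)C[Si](C)(C)C | starting material
9 | but-2-yn-1-ol | CC#CCO | starting material
10 | bromo[3-(trimethylsilyl)prop-1-en-2-yl]magnesium | C=C([Mg]Br)C[Si](C)(C)C | intermediate (not isolated)
11 | 3-methyl-4-[3-(trimethylsilyl)prop-1-en-2-yl]-2,5-dihydro-1,2-oxamagnesole | CC1=C(C(=C)C[Si](C)(C)C)CO[Mg]1 | intermediate (not isolated)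
12 | (2Z)-3-iodo-2-[3-(trimethylsilyl)prop-1-en-2-yl]but-2-en-1-ol | C/C(I)=C(/CO)C(=C)C[Si](C)(C)C | intermediate
13 | tert-butyl({(2Z)-3-iodo-2-[3-(trimethylsilyl)prop-1-en-2-yl]but-2-en-1-yl}oxy)dimethylsilane | C/C(I)=C(/CO[Si](C)(C)C(C)(C)C)C(=C)C[Si](C)(C)C | intermediate
14 | (4S)-4-benzyl-3-[(2E)-7-(9-borabicyclo[3.3.1]nonan-9-yl)-4,4-dimethylhept-2-enoyl]-1,3-oxazolidin-2-one | O=C(/C=C/C(C)(C)CCCB1C2CCCC1CCC2)N1[C@@H](Cc2ccccc2)COC1=O | intermediate (not isolated)
15 | (4S)-4-benzyl-3-[(2E,8Z)-9-({[tert-butyl(dimethyl)silyl]oxy}methyl)-4,4,8-trimethyl-10-[(trimethylsilyl)methyl]undeca-2,8,10-trienoyl]-1,3-oxazolidin-2-one | O=C(/C=C/C(C)(C)CCC/C(C)=C(\CO[Si](C)(C)C(C)(C)C)C(=C)C[Si](C)(C)C)N1[C@@H](Cc2ccccc2)COC1=O | intermediate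
16 | (4S)-4-benzyl-3-{[(1S,4aS,8aS)-4-({[tert-butyl(dimethyl)silyl]oxy}methyl)-4a,8,8-trimethyl-3-[(trimethylsilyl)methyl]-1,2,4a,5,6,7,8,8a-octahydronaphthalen-1-yl]carbonyl}-1,3-oxazolidin-2-one | C[Si](C)(C)CC1=C(CO[Si](C)(C)C(C)(C)C)[C@@]2(C)CCCC(C)(C)[C@@H]2[C@H](C1)C(=O)N3[C@@H](Cc4ccccc4)COC3=O | intermediate
17 | (1S,4aS,8aS)-4-({[tert-butyl(dimethyl)silyl]oxy}methyl)-4a,8,8-trimethyl-3-[(trimethylsilyl)methyl]-1,2,4a,5,6,7,8,8a-octahydronaphthalene-1-carboperoxoic acid (lithium salt in the flask) | C[Si](C)(C)CC1=C(CO[Si](C)(C)C(C)(C)C)[C@@]2(C)CCCC(C)(C)[C@@H]2[C@H](C1)C(=O)OO | intermediate (not isolated)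
18 | (1S,4aS,8aS)-4-({[tert-butyl(dimethyl)silyl]oxy}methyl)-4a,8,8-trimethyl-3-[(trimethylsilyl)methyl]-1,2,4a,5,6,7,8,8a-octahydronaphthalene-1-carboxylic acid | C[Si](C)(C)CC1=C(CO[Si](C)(C)C(C)(C)C)[C@@]2(C)CCCC(C)(C)[C@@H]2[C@H](C1)C(=O)O | intermediate
19 | 2-sulfanylidenepyridin-1(2H)-yl (1S,4aS,8aS)-4-({[tert-butyl(dimethyl)silyl]oxy}methyl)-4a,8,8-trimethyl-3-[(trimethylsilyl)methyl]-1,2,4a,5,6,7,8,8a-octahydronaphthalene-1-carboxylate | C[Si](C)(C)CC1=C(CO[Si](C)(C)C(C)(C)C)[C@@]2(C)CCCC(C)(C)[C@@H]2[C@H](C1)C(=O)ON3C=CC=CC3=S | intermediate (not isolated)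
20 | tert-butyl(dimethyl)({(4aS,8aS)-5,5,8a-trimethyl-2-[(trimethylsilyl)methyl]-3,4,4a,5,6,7,8,8a-octahydronaphthalen-1-yl}methoxy)silane | C[Si](C)(C)CC1=C(CO[Si](C)(C)C(C)(C)C)[C@@]2(C)CCCC(C)(C)[C@@H]2CC1 | intermediate
21 | [(1S,4aS,8aS)-5,5,8a-trimethyl-2-methylidenedecahydronaphthalen-1-yl]methanol | C=C1CC[C@H]2C(C)(C)CCC[C@]2(C)[C@H]1CO | intermediate
22 | (1S,4aS,8aS)-5,5,8a-trimethyl-2-methylidenedecahydronaphthalene-1-carbaldehyde | C=C1CC[C@H]2C(C)(C)CCC[C@]2(C)[C@H]1C=O | intermediate
23 | methyl 3-methylbut-2-enoate | CC(C)=CC(=O)OC | starting material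
24 | lithium 1-methoxy-3-methylbuta-1,3-dien-1-olate | C=C(C)C=C(OC)O[Li] | intermediate (not isolated)
25 | tert-butyl[(1-methoxy-3-methylbuta-1,3-dien-1-yl)oxy]dimethylsilane | C=C(C)C=C(OC)O[Si](C)(C)C(C)(C)C | intermediate
26 | methyl (2E,5S)-5-hydroxy-3-methyl-5-[(1S,4aS,8aS)-5,5,8a-trimethyl-2-methylidenedecahydronaphthalen-1-yl]pent-2-enoate | C=C1CC[C@H]2C(C)(C)CCC[C@]2(C)[C@H]1[C@H](C/C(C)=C/C(=O)OC)O | intermediate
27 | methyl (2E,5S)-5-acetoxy-3-methyl-5-[(1S,4aS,8aS)-5,5,8a-trimethyl-2-methylidenedecahydronaphthalen-1-yl]pent-2-enoate | C=C1CC[C@H]2C(C)(C)CCC[C@]2(C)[C@H]1[C@H](C/C(C)=C/C(=O)OC)OC(C)=O | target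

**Step count and risks**

Total steps: 13. Longest linear sequence: 10 steps (1 → 4 → 7 → 15 → 16 → 18 → 20 → 21 → 22 → 26 → 27; steps 1, 2, 5, 6, 7, 8, 9, 10, 12, 13).

Steps most likely to fail:

1. Step 6. The cycloaddition may stall because the C5–C10 bond joins a carbon next to the C4 quaternary centre to a fully substituted diene terminus; the Lewis acid may also degrade the allylsilane diene, or exo closure may compete. Fallback (sets out from 15, comes back at 20): the activation mode is changed from a chelated Lewis acid complex to iminium catalysis. Compound 15 is reduced with LiBH4/MeOH in Et2O, which releases the auxiliary and gives the trienol F1. MnO2 oxidises it to the trienal F2. (2S,5S)-5-Benzyl-2-tert-butyl-3-methylimidazolidin-4-one trifluoroacetate (20 mol %) in wet MeCN should then effect the organocatalytic intramolecular Diels–Alder reaction of the trienal through its E iminium ion, one face of which is covered by the benzyl group, to give the trans-fused aldehyde cycloadduct F3 with the same configuration at C5 and C10. Stoichiometric RhCl(PPh3)3 in hot toluene (Tsuji–Wilkinson decarbonylation) removes the formyl group and gives 20.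

2. Step 3. The branched alkenyl Grignard reagent may add too slowly to the magnesium alkoxide, or decompose on prolonged heating, so that little carbometalation occurs. Fallback (sets out from 9, comes back at 21): the silylmethyl carbon is given up at this stage and the exocyclic carbon is introduced after the cycloaddition.
   - From 9, CH2=CHMgCl (THF/toluene, 70 °C) and then I2 give, through the cyclic magnesium alkoxide F4, the iodo dienol F5.
   - TBSCl/imidazole gives the silyl ether F6, and coupling with borane 14 under the conditions of step 5 gives the triene imide F7.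
   - Me2AlCl as in step 6 gives the trans-fused cycloadduct F8 (C8–H in place of C8–CH2SiMe3).
   - LiOH/H2O2 gives, through the peracid F9, the acid F10; Barton decarboxylation through the thiohydroxamate ester F11 gives the octalin silyl ether F12.
   - BH3·THF adds to the C8=C9 bond from the α face (anti to the C10 methyl) to give the alkylborane F13, and NaOH/H2O2 gives the 8α-alcohol F14 with H-9 α.
   - Dess–Martin oxidation gives the C8 ketone F15, in which C9 keeps its equatorial substituent; Lombardo methylenation (Zn, CH2Br2, TiCl4) gives the methylidene silyl ether F16; Bu4NF then gives 21.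

3. Step 12. Facial selectivity at the hindered aldehyde may be poor, or the β,γ-unsaturated aldehyde may epimerise at C9 or isomerise into conjugation under the Lewis acid before it is attacked. Fallback (sets out from 22, comes back at 26): the chain is built in two two-carbon stages with catalyst control instead of one vinylogous aldol. A D-proline-catalysed direct aldol reaction of 22 with acetone (catalyst control matched with the Felkin–Anh preference) should give the β-hydroxy ketone F17. TESCl/imidazole gives the silyl ether F18. Horner–Wadsworth–Emmons olefination with trimethyl phosphonoacetate/NaH gives the E enoate F19, from which the minor Z isomer would be separated. HF·pyridine removes the silyl group and gives 26.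

Further compounds
F1 | step 6 | (2E,8Z)-9-({[tert-butyl(dimethyl)silyl]oxy}methyl)-4,4,8-trimethyl-10-[(trimethylsilyl)methyl]undeca-2,8,10-trien-1-ol | OC/C=C/C(C)(C)CCC/C(C)=C(\CO[Si](C)(C)C(C)(C)C)C(=C)C[Si](C)(C)C
F2 | step 6 | (2E,8Z)-9-({[tert-butyl(dimethyl)silyl]oxy}methyl)-4,4,8-trimethyl-10-[(trimethylsilyl)methyl]undeca-2,8,10-trienal | O=C/C=C/C(C)(C)CCC/C(C)=C(\CO[Si](C)(C)C(C)(C)C)C(=C)C[Si](C)(C)C
F3 | step 6 | (1S,4aS,8aS)-4-({[tert-butyl(dimethyl)silyl]oxy}methyl)-4a,8,8-trimethyl-3-[(trimethylsilyl)methyl]-1,2,4a,5,6,7,8,8a-octahydronaphthalene-1-carbaldehyde | C[Si](C)(C)CC1=C(CO[Si](C)(C)C(C)(C)C)[C@@]2(C)CCCC(C)(C)[C@@H]2[C@H](C1)C=O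
F4 | step 3 | 4-ethenyl-3-methyl-2,5-dihydro-1,2-oxamagnesole | CC1=C(C=C)CO[Mg]1
F5 | step 3 | (2Z)-2-ethenyl-3-iodobut-2-en-1-ol | C/C(I)=C(/CO)C=C
F6 | step 3 | tert-butyl{[(2Z)-2-ethenyl-3-iodobut-2-en-1-yl]oxy}dimethylsilane | C/C(I)=C(/CO[Si](C)(C)C(C)(C)C)C=C
F7 | step 3 | (4S)-4-benzyl-3-[(2E,8Z)-9-({[tert-butyl(dimethyl)silyl]oxy}methyl)-4,4,8-trimethylundeca-2,8,10-trienoyl]-1,3-oxazolidin-2-one | O=C(/C=C/C(C)(C)CCC/C(C)=C(\CO[Si](C)(C)C(C)(C)C)C=C)N1[C@@H](Cc2ccccc2)COC1=O
F8 | step 3 | (4S)-4-benzyl-3-{[(1S,4aS,8aS)-4-({[tert-butyl(dimethyl)silyl]oxy}methyl)-4a,8,8-trimethyl-1,2,4a,5,6,7,8,8a-octahydronaphthalen-1-yl]carbonyl}-1,3-oxazolidin-2-one | C1=C(CO[Si](C)(C)C(C)(C)C)[C@@]2(C)CCCC(C)(C)[C@@H]2[C@H](C1)C(=O)N3[C@@H](Cc4ccccc4)COC3=O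
F9 | step 3 | (1S,4aS,8aS)-4-({[tert-butyl(dimethyl)silyl]oxy}methyl)-4a,8,8-trimethyl-1,2,4a,5,6,7,8,8a-octahydronaphthalene-1-carboperoxoic acid | C1=C(CO[Si](C)(C)C(C)(C)C)[C@@]2(C)CCCC(C)(C)[C@@H]2[C@H](C1)C(=O)OO
F10 | step 3 | (1S,4aS,8aS)-4-({[tert-butyl(dimethyl)silyl]oxy}methyl)-4a,8,8-trimethyl-1,2,4a,5,6,7,8,8a-octahydronaphthalene-1-carboxylic acid | C1=C(CO[Si](C)(C)C(C)(C)C)[C@@]2(C)CCCC(C)(C)[C@@H]2[C@H](C1)C(=O)O
F11 | step 3 | 2-sulfanylidenepyridin-1(2H)-yl (1S,4aS,8aS)-4-({[tert-butyl(dimethyl)silyl]oxy}methyl)-4a,8,8-trimethyl-1,2,4a,5,6,7,8,8a-octahydronaphthalene-1-carboxylate | C1=C(CO[Si](C)(C)C(C)(C)C)[C@@]2(C)CCCC(C)(C)[C@@H]2[C@H](C1)C(=O)ON3C=CC=CC3=S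
F12 | step 3 | tert-butyl(dimethyl){[(4aS,8aS)-5,5,8a-trimethyl-3,4,4a,5,6,7,8,8a-octahydronaphthalen-1-yl]methoxy}silane | C1=C(CO[Si](C)(C)C(C)(C)C)[C@@]2(C)CCCC(C)(C)[C@@H]2CC1
F13 | step 3 | [(1S,2R,4aS,8aS)-1-({[tert-butyl(dimethyl)silyl]oxy}methyl)-5,5,8a-trimethyldecahydronaphthalen-2-yl]borane | B[C@@H]1CC[C@H]2C(C)(C)CCC[C@]2(C)[C@H]1CO[Si](C)(C)C(C)(C)C
F14 | step 3 | (1S,2R,4aS,8aS)-1-({[tert-butyl(dimethyl)silyl]oxy}methyl)-5,5,8a-trimethyldecahydronaphthalen-2-ol | O[C@@H]1CC[C@H]2C(C)(C)CCC[C@]2(C)[C@H]1CO[Si](C)(C)C(C)(C)C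
F15 | step 3 | (1S,4aS,8aS)-1-({[tert-butyl(dimethyl)silyl]oxy}methyl)-5,5,8a-trimethyloctahydronaphthalen-2(1H)-one | O=C1CC[C@H]2C(C)(C)CCC[C@]2(C)[C@H]1CO[Si](C)(C)C(C)(C)C
F16 | step 3 | tert-butyl(dimethyl){[(1S,4aS,8aS)-5,5,8a-trimethyl-2-methylidenedecahydronaphthalen-1-yl]methoxy}silane | C=C1CC[C@H]2C(C)(C)CCC[C@]2(C)[C@H]1CO[Si](C)(C)C(C)(C)C
F17 | step 12 | (4S)-4-hydroxy-4-[(1S,4aS,8aS)-5,5,8a-trimethyl-2-methylidenedecahydronaphthalen-1-yl]butan-2-one | C=C1CC[C@H]2C(C)(C)CCC[C@]2(C)[C@H]1[C@H](CC(C)=O)O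
F18 | step 12 | (4S)-4-[(triethylsilyl)oxy]-4-[(1S,4aS,8aS)-5,5,8a-trimethyl-2-methylidenedecahydronaphthalen-1-yl]butan-2-one | C=C1CC[C@H]2C(C)(C)CCC[C@]2(C)[C@H]1[C@H](CC(C)=O)O[Si](CC)(CC)CC
F19 | step 12 | methyl (2E,5S)-3-methyl-5-[(triethylsilyl)oxy]-5-[(1S,4aS,8aS)-5,5,8a-trimethyl-2-methylidenedecahydronaphthalen-1-yl]pent-2-enoate | C=C1CC[C@H]2C(C)(C)CCC[C@]2(C)[C@H]1[C@H](C/C(C)=C/C(=O)OC)O[Si](CC)(CC)CC
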